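## Structural features

The target is a 3,3''-linked dimer of two 2-(4-methoxyphenyl)chroman-4-ones (flavanones). Unit 1 carries free hydroxyls at C5 and C7, unit 2 a hydroxyl at C5'' and a methoxyl at C7'', so the halves differ by one O-methyl group and the molecule is pseudo-C2-symmetric. The single bond C3–C3'' joins the two pyranone rings and creates a run of four contiguous stereocentres, C2–C3–C3''–C2''; each ring is 2,3-trans and the absolute configuration is 2S,3R,2''S,3''R. C3 and C3'' are α to a ketone and β to an aryloxy group, so base opens either ring to a chalcone (E1cB) and erases C2 and C3 together. The C2–O1 and C2''–O1'' bonds are 4-methoxybenzylic ethers and ionise under acid, and the phloroglucinol-type rings are easily oxidised. The real difficulty is the congested C3–C3'' bond between two enolisable stereocentres of defined absolute sense, made while two almost identical halves are kept distinct. The feature used here is the chain C2–C3–C3''–C2'': it has an aryl group and an oxygen at each end and an aroyl group (C4, C4'') on each inner carbon. Tying C2 and C2'' through one oxygen gives a 2,5-diaryl-3,4-diaroyloxolane, the adduct of a diaryl carbonyl ylide and an (E)-1,4-diaroylethene, and the ortho hydroxyls of the aroyl groups (the future O1 and O1'') are placed to take over the benzylic carbons from the ring oxygen.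

## Logic of the disconnections

16 ⇒ 15. The three O–CH2Ph bonds at O5, O7 and O5'' are cut. All spectator phenols are masked by one type of group, so that a single neutral hydrogenolysis ends the route and no Lewis acid meets the acid-labile C2–O bonds or the enolisable C3/C3'' centres. Nothing is gained in skeleton; the gain is a mild last step. The forward step must leave the flavanone benzylic C–O bonds and the ketones alone.

15 ⇒ 13 (through 14). O1–C2 and O1''–C2'' are cut and C2 and C2'' are joined through one oxygen. These are the bonds that form reversibly under acid and settle in the trans arrangement, so C2 and C2'' drop out of the stereochemical problem and 13 may be any mixture of epimers at these two carbons. Two six-membered heterocycles become one five-membered ring that is a cycloadduct. The forward step must ionise only the benzylic C–O bonds and deliver the cations to the ortho phenols without enolisation or elimination at C3/C3''.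

13 ⇒ 9 + 11 (through 12). C2–C3 and C2''–C3'' are cut. This unravels the oxolane into a symmetric three-atom dipole and an alkene whose double bond is the future C3–C3'' bond, so the hindered central bond is never made between two stereocentres. One ring and four stereocentres are removed, and the two fragments are of similar size. The forward step must keep the E geometry, select one alkene face, and open the oxirane at C–C rather than C–O.

9 ⇒ 3 + 8. The C=C bond is cut (olefination). The two unlike halves then come from two separate acetophenones, which guarantees the unsymmetrical substitution. A stabilised ylide needs no added base and gives the E alkene; the forward step must not turn the ortho phenols into phenoxides that would add to the enedione.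

8 ⇒ 6 ⇒ 5 ⇒ 4 (through 7). The P=C unit, the C–Br bond and one O–CH2Ph bond are removed in turn. Each cut is a standard functional-group change on an acetophenone; the demand is side-chain over ring bromination and alkylation of only the non-chelated hydroxyl.

3 ⇒ 2 ⇒ 1. The aldehyde oxygen is removed (methyl ketone oxidation level) and two O–CH2Ph bonds are cut. The demand is oxidation of the methyl group only, and retention of the chelated hydroxyl in the alkylation.

11 ⇒ 10. The two C–O bonds of the oxirane are cut back to the alkene. The demand is a non-acidic oxidant, because 11 rearranges readily under acid.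

## Other disconnections considered

Alternative 1: The cut runs through C3–C4 and O1–C2, so the pyran ring of unit 1 is made last and unit 2 enters finished. In the forward step, acid removes methanol from the phenol acetal A3 to give an ortho-quinone methide with a methoxy group on the methide carbon. This adds as an oxa-diene to the styrene double bond of the 3-styrylflavanone A2 and gives the 4-methoxychroman A1.
- In favour: the [4+2] addition of ortho-quinone methides to styrenes is an established reaction type; the E-styrene becomes the 2,3-trans pair of unit 1; C2'' can be taken from a natural (2S)-flavanone, so no asymmetric catalyst is needed.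
- Against: A2 is not itself a chiral-pool compound. A styryl group must be attached to C3'' of a flavanone whose enolate opens to the chalcone, which puts C2'' at risk. The styrene face is chosen only by the neighbouring C3'' centre across a rotating single bond. The acid that forms the quinone methide can also ionise the C2''–O1'' bond. A1 is one oxidation level short at C4, so the methyl ether must be turned into the ketone next to three other oxygen-bearing benzylic C–H positions.
- Comparison: on structure the alternative is the better in taking absolute configuration from an existing stereocentre, and the equal in convergence. On mechanism its cycloaddition is better precedented, but the sense of 1,2-induction is open, whereas the chosen plan sets C3 and C3'' together from alkene geometry and one face. On step economy the chosen plan is shorter after the key step (two steps against a redox correction plus deprotection) and does not build the C3–C3'' link on a base-labile flavanone.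

Alternative 2: The cut runs through O1–C2 and O1''–C2'', both pyranone rings at once, back to the bis-chalcone A5. In the forward step a bifunctional tertiary amine–thiourea catalyst activates each 2'-hydroxyl and enone in turn; two oxa-Michael closures and two enol protonations give the bis-flavanone A4.
- In favour: it is the shortest route on paper, redox-neutral, follows the usual chalcone-to-flavanone logic, needs no photochemistry, and the trans rings are the thermodynamic ones.
- Against: four stereocentres arise in two separate events. The relation between C3 and C3'' is fixed only in the second protonation, with nothing that relays the sense of the first ring to the second. Oxa-Michael closure of unactivated 2'-hydroxychalcones is reversible under amine bases, which erodes enantiopurity. A5 is a twisted, cross-conjugated diene-dione, hindered at both β-carbons. The 5''-O-methyl group of A4 must later be cleaved by a Lewis acid next to acid-labile C2–O bonds.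
- Comparison: the alternative is the better in step count and operational simplicity. In precedent neither is better, since both rest on an asymmetric catalytic step not yet shown on this substrate class. On structure and mechanism the chosen plan is better: C3/C3'' come from one face selection plus alkene geometry, and C2/C2'' are left to thermodynamics.

Alternative 3: The cut runs through O1''–C2'', with the cyclopropane bond C2''–C3 restored, back to the donor–acceptor cyclopropane A7. In the forward step a Lewis acid chelated by the hydroxyaroyl ketone polarises the C2''–C3 bond, the phenol attacks C2'' from the rear with inversion, and C3 leaves as an enolate that is protonated to the methylene of the flavanone A6.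
- In favour: stereospecific ring-opening of donor–acceptor cyclopropanes by heteroatom nucleophiles is a well-studied reaction type; the configuration of A7 is transferred to C2''/C3'' of a trans-flavanone without any equilibrium; strain release drives the step.
- Against: only unit 2 is made. In A6, C3 is a methylene, so unit 1 still needs a C2–C3 bond formation, selective removal of one ortho benzyl group and ring closure. C3 must then be created in the right sense relative to C3'' under enolising conditions that also threaten unit 2. The 4-methoxyphenyl donor invites SN1 ionisation and loss of stereospecificity, and a 5''-O-methyl group again remains to be cleaved.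
- Comparison: the alternative is the better in relying on a known, stereospecific bond formation for two of the four centres. It is the equal in exposing a 4-methoxybenzylic carbon to a chelating Lewis acid. It is the weaker in step economy (one ring per key step, then at least four more steps) and in leaving the C3/C3'' relation to a late enolate protonation, which the chosen plan avoids.

Key step: step 8

Remarks on the chemistry (assumptions):
- The spectator oxygen ortho to the carbonyl of unit 2 is carried as a benzyl ether, not a methyl ether. The skeletons of dipolarophile and cycloadduct are unchanged; the route ends with one hydrogenolysis and no boron trihalide demethylation.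
- The ortho phenols stay free from the start, because they are the chelating handle in step 8 and the nucleophiles in step 9. The enedione is therefore assembled without added base.
- 11 is used as the racemate, since both of its stereocentres vanish in the planar ylide.
- The antipode of the ligand that opens the si,si face of 9 cannot be fixed in advance; the one leading to (3R,4R) in the oxolane is assumed.
- (3R,4R) in the oxolane corresponds to (3R,3''R) in the target.
- 3 is drawn as the free glyoxal, although it should rest as its hydrate or cyclic hemiacetal.
- The dipole in step 8 can lie either way round over the two unlike aroyl groups, so the adduct should form as two isomers with the same (3R,4R) pair that differ at both aryl-bearing carbons. The number 13 stands for this unseparated pair, named and drawn as the (2R,5S) isomer; its companion is the (2S,3R,4R,5R) 2,5-bis-epimer.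

## Route

Step 1
Reactants: 1 2',4',6'-trihydroxyacetophenone
Product: 2 1-[2,4-bis(benzyloxy)-6-hydroxyphenyl]ethan-1-one
Conditions: BnBr (2.1 equiv), K2CO3 (2.2 equiv), acetone, reflux
Reagents that add atoms: benzyl bromide, BrCc1ccccc1
Why: Williamson ether synthesis; the hydroxyl locked in the hydrogen bond to the acetyl oxygen is the least nucleophilic, so the para and one ortho hydroxyl are alkylated and the chelated one stays free for steps 8 and 9.

Step 2
Reactants: 2 1-[2,4-bis(benzyloxy)-6-hydroxyphenyl]ethan-1-one
Product: 3 2-[2,4-bis(benzyloxy)-6-hydroxyphenyl]-2-oxoacetaldehyde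
Conditions: SeO2 (1.3 equiv), 1,4-dioxane/H2O (20:1), 90 °C
Reagents that add atoms: selenium dioxide, O=[Se]=O
Why: Riley oxidation of an aryl methyl ketone, which takes the enolisable methyl group to the aldehyde level and stops there in wet dioxane; benzyl ethers and the chelated phenol are expected to survive.

Step 3
Reactants: 4 2',6'-dihydroxy-4'-methoxyacetophenone
Product: 5 1-[2-(benzyloxy)-6-hydroxy-4-methoxyphenyl]ethan-1-one
Conditions: BnBr (1.05 equiv), K2CO3 (1.1 equiv), acetone, reflux
Reagents that add atoms: benzyl bromide, BrCc1ccccc1
Why: Williamson ether synthesis; of the two equivalent hydroxyls only the one not engaged in the hydrogen bond reacts, and after the first alkylation the remaining hydroxyl is chelated, so mono-benzylation should be clean.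

Step 4
Reactants: 5 1-[2-(benzyloxy)-6-hydroxy-4-methoxyphenyl]ethan-1-one
Product: 6 1-[2-(benzyloxy)-6-hydroxy-4-methoxyphenyl]-2-bromoethan-1-one
Conditions: CuBr2 (2.1 equiv), EtOAc/CHCl3 (1:1), reflux
Reagents that add atoms: copper dibromide, [Cu+2].[Br-].[Br-]
Why: Side-chain α-bromination of a hydroxyacetophenone by CuBr2, which brominates through the copper-bound enol and therefore prefers the methyl group over the activated ring.

Step 5
Reactants: 6 1-[2-(benzyloxy)-6-hydroxy-4-methoxyphenyl]-2-bromoethan-1-one
Product: 8 1-[2-(benzyloxy)-6-hydroxy-4-methoxyphenyl]-2-(triphenyl-λ5-phosphanylidene)ethan-1-one, via phosphonium bromide 7 (not isolated)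
Conditions: PPh3, toluene, 60 °C; then aq. Na2CO3, CH2Cl2, 0 °C
Reagents that add atoms: triphenylphosphine, c1ccc(cc1)P(c1ccccc1)c1ccccc1
Why: SN2 quaternisation of the phosphine by the phenacyl bromide, then deprotonation of the acidic P–CH2–C=O methylene to the stabilised acyl ylide; the chelated phenol is far less acidic than the phosphonium methylene and stays protonated.

Step 6
Reactants: 3 2-[2,4-bis(benzyloxy)-6-hydroxyphenyl]-2-oxoacetaldehyde; 8 1-[2-(benzyloxy)-6-hydroxy-4-methoxyphenyl]-2-(triphenyl-λ5-phosphanylidene)ethan-1-one
Product: 9 (2E)-1-[2,4-bis(benzyloxy)-6-hydroxyphenyl]-4-[2-(benzyloxy)-6-hydroxy-4-methoxyphenyl]but-2-ene-1,4-dione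
Conditions: CH2Cl2, rt, exclusion of light
Reagents that add atoms: none
Why: Wittig olefination of the aldehyde carbon of the glyoxal by a stabilised ylide, which is E-selective and needs no added base, so the ortho phenols are not converted into phenoxides that could add to the new enedione.

Step 7
Reactants: 10 (E)-4,4'-dimethoxystilbene
Product: 11 trans-2,3-bis(4-methoxyphenyl)oxirane (racemate)
Conditions: dimethyldioxirane (acetone solution, 1.2 equiv), CH2Cl2, 0 °C
Reagents that add atoms: dimethyldioxirane, CC1(C)OO1
Why: Concerted, stereospecific oxygen transfer from the dioxirane to the electron-rich alkene (E gives trans) under neutral conditions, which spares the very acid-labile oxirane; the racemate suffices because its stereocentres are erased in step 8.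

Step 8
Reactants: 9 (2E)-1-[2,4-bis(benzyloxy)-6-hydroxyphenyl]-4-[2-(benzyloxy)-6-hydroxy-4-methoxyphenyl]but-2-ene-1,4-dione; 11 trans-2,3-bis(4-methoxyphenyl)oxirane
Product: 13 {(2R,3R,4R,5S)-4-[2,4-bis(benzyloxy)-6-hydroxybenzoyl]-2,5-bis(4-methoxyphenyl)oxolan-3-yl}[2-(benzyloxy)-6-hydroxy-4-methoxyphenyl]methanone, via carbonyl ylide 12 (not isolated)
Conditions: Sc(OTf)3 (10 mol %), chiral N,N'-dioxide ligand (pipecolic-acid-derived, 2,6-diisopropylanilide arms; 12 mol %) of the handedness that gives the (3R,4R) oxolane, 9,10-dicyanoanthracene (5 mol %), 2,6-di-tert-butylpyridine (20 mol %), 4 Å MS, MeCN/CH2Cl2 (1:1), 420 nm LEDs, −30 °C, 11 (1.5 equiv) added slowly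
Reagents that add atoms: none
Why: Proposed new method: photoexcited 9,10-dicyanoanthracene oxidises 11 to its radical cation, the oxirane C–C bond opens and back electron transfer gives the planar exo,exo carbonyl ylide 12, which adds across the C=C bond of 9 held on the chiral N,N'-dioxide complex of Sc(OTf)3 as a six-membered chelate through one ketone oxygen and its ortho phenol; the closest known reaction type is the cyanoarene-sensitised carbonyl ylide cycloaddition of 2,3-diaryloxiranes to electron-poor alkenes, and what is new is its union with chiral-Lewis-acid face control, which is known for 2'-hydroxychalcones bound to chiral Sc(OTf)3 complexes. The oxolane ring closes by a suprafacial [π4s+π2s] 1,3-dipolar cycloaddition in which C2–C3 and C2''–C3'' form in one event, or at most in a fast two-stage closure on the scandium enolate without bond rotation. C3 and C3'' (oxolane C4 and C3) are trans because the E geometry of 9 is carried over, and their absolute sense (R,R) follows from bonding on the si face of both olefinic carbons, the face left open by the ligand; since 9 is pseudo-C2-symmetric about the axis perpendicular to the enedione plane, chelation at either hydroxyaroyl end exposes the same face, so the two binding modes are matched. The two aryl-bearing centres are cis to each other because the W-shaped ylide adds suprafacially. Which way round the dipole lies over the two unlike aroyl groups is not controlled, and either hydroxyaroyl end can be the chelated one, so the isomer with both aryl groups on the opposite ring face (the 2,5-bis-epimer) should form beside the drawn one; it has the same C3/C3'' pair, is not separated, and is carried on under the number 13 because step 9 rewrites both aryl-bearing centres. The step needs addition to C=C rather than C=O (the di-ortho-substituted, chelated ketones are shielded), a preference for bound over free dipolarophile (the bound enedione has the lower LUMO for the nucleophilic dipole), retention of the E geometry (420 nm light is absorbed mainly by the sensitiser, low temperature) and survival of the acid-labile oxirane (hindered pyridine to take up TfOH released on chelation, sieves, slow addition of 11).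

Step 9
Reactants: 13 {(2R,3R,4R,5S)-4-[2,4-bis(benzyloxy)-6-hydroxybenzoyl]-2,5-bis(4-methoxyphenyl)oxolan-3-yl}[2-(benzyloxy)-6-hydroxy-4-methoxyphenyl]methanone (as obtained in step 8, benzylic epimers unseparated)
Product: 15 (2S,3R,2''S,3''R)-5,7,5''-tris(benzyloxy)-7''-methoxy-2,2''-bis(4-methoxyphenyl)-[3,3''-bichromane]-4,4''-dione, via mono-flavanone carbinol 14 (not isolated)
Conditions: CSA (20 mol %), (CF3)2CHOH/CH2Cl2 (1:1), 4 Å MS, 0 °C to rt
Reagents that add atoms: none
Why: Proposed new method: the acid protonates the ring oxygen, a 4-methoxybenzylic C–O bond ionises (SN1), the ortho phenol of the aroyl group on the neighbouring carbon captures the cation in a six-membered closure to give 14 (drawn for closure of unit 1 first; the order does not matter), whose benzylic hydroxyl then leaves as water and is replaced in the same way by the second phenol. C2 and C2'' should end up trans to C3 and C3'' whatever their configuration in the adduct, so both dipole-orientation isomers carried as 13 converge on 15, because aryl ether formation at these 4-methoxybenzylic carbons is reversible and the 2,3-diequatorial rings are the more stable, while C3 and C3'' are never part of a cation or an enol. The closest known reaction types are the acid cyclodehydration of 3-aryl-3-hydroxy-1-(2-hydroxyaryl)propan-1-ones to flavanones and the acid-induced benzylic C–O ionisation of 2,5-diaryltetrahydrofurans with capture of the cation, as in lignan chemistry.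

Step 10
Reactants: 15 (2S,3R,2''S,3''R)-5,7,5''-tris(benzyloxy)-7''-methoxy-2,2''-bis(4-methoxyphenyl)-[3,3''-bichromane]-4,4''-dione
Product: 16 ruixianglangdusu B, (2S,3R,2''S,3''R)-5,7,5''-trihydroxy-7''-methoxy-2,2''-bis(4-methoxyphenyl)-[3,3''-bichromane]-4,4''-dione
Conditions: H2 (1 atm), Pd/C (10%), EtOAc/THF, rt
Reagents that add atoms: none
Why: Heterogeneous hydrogenolysis of the three aryl benzyl ethers under neutral conditions; at one atmosphere and short reaction time the flavanone C2–O bonds, the ketones, the aryl methyl ethers and the C3/C3'' centres are not expected to be touched.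

## Compound list

1 | 2',4',6'-trihydroxyacetophenone | CC(=O)c1c(O)cc(O)cc1O | starting material
2 | 1-[2,4-bis(benzyloxy)-6-hydroxyphenyl]ethan-1-one | CC(=O)c1c(O)cc(OCc2ccccc2)cc1OCc1ccccc1 | intermediate
3 | 2-[2,4-bis(benzyloxy)-6-hydroxyphenyl]-2-oxoacetaldehyde (arylglyoxal, drawn as the free aldehyde) | O=CC(=O)c1c(O)cc(OCc2ccccc2)cc1OCc1ccccc1 | intermediate
4 | 2',6'-dihydroxy-4'-methoxyacetophenone | CC(=O)c1c(O)cc(OC)cc1O | starting material
5 | 1-[2-(benzyloxy)-6-hydroxy-4-methoxyphenyl]ethan-1-one | CC(=O)c1c(O)cc(OC)cc1OCc1ccccc1 | intermediate
6 | 1-[2-(benzyloxy)-6-hydroxy-4-methoxyphenyl]-2-bromoethan-1-one | O=C(CBr)c1c(O)cc(OC)cc1OCc1ccccc1 | intermediate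
7 | {2-[2-(benzyloxy)-6-hydroxy-4-methoxyphenyl]-2-oxoethyl}triphenylphosphonium bromide (not isolated) | [Br-].O=C(C[P+](c1ccccc1)(c1ccccc1)c1ccccc1)c1c(O)cc(OC)cc1OCc1ccccc1 | intermediate
8 | 1-[2-(benzyloxy)-6-hydroxy-4-methoxyphenyl]-2-(triphenyl-λ5-phosphanylidene)ethan-1-one | O=C(C=P(c1ccccc1)(c1ccccc1)c1ccccc1)c1c(O)cc(OC)cc1OCc1ccccc1 | intermediate
9 | (2E)-1-[2,4-bis(benzyloxy)-6-hydroxyphenyl]-4-[2-(benzyloxy)-6-hydroxy-4-methoxyphenyl]but-2-ene-1,4-dione | O=C(/C=C/C(=O)c1c(O)cc(OC)cc1OCc1ccccc1)c1c(O)cc(OCc2ccccc2)cc1OCc1ccccc1 | intermediate
10 | (E)-4,4'-dimethoxystilbene | COc1ccc(/C=C/c2ccc(OC)cc2)cc1 | starting material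
11 | trans-2,3-bis(4-methoxyphenyl)oxirane (racemate; the 2S,3S enantiomer is drawn) | COc1ccc([C@@H]2O[C@H]2c2ccc(OC)cc2)cc1 | intermediate
12 | exo,exo carbonyl ylide, bis(4-methoxybenzylidene)oxonium ylide (not isolated) | COc1ccc(/C=[O+]/[CH-]c2ccc(OC)cc2)cc1 | intermediate
13 | {(2R,3R,4R,5S)-4-[2,4-bis(benzyloxy)-6-hydroxybenzoyl]-2,5-bis(4-methoxyphenyl)oxolan-3-yl}[2-(benzyloxy)-6-hydroxy-4-methoxyphenyl]methanone (aryl groups 2,5-cis, aroyl groups 3,4-trans, unit 1 aroyl cis to its neighbouring aryl; carried forward with its unseparated (2S,3R,4R,5R) 2,5-bis-epimer from the reversed dipole orientation) | COc1ccc([C@H]2O[C@@H](c3ccc(OC)cc3)[C@H](C(=O)c3c(O)cc(OC)cc3OCc3ccccc3)[C@H]2C(=O)c2c(O)cc(OCc3ccccc3)cc2OCc2ccccc2)cc1 | intermediate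
14 | (2S,3R)-5,7-bis(benzyloxy)-3-{(2R,3R)-1-[2-(benzyloxy)-6-hydroxy-4-methoxyphenyl]-3-hydroxy-3-(4-methoxyphenyl)-1-oxopropan-2-yl}-2-(4-methoxyphenyl)chroman-4-one (not isolated; drawn for closure of unit 1 first from the drawn isomer of 13) | COc1ccc([C@H]2Oc3cc(OCc4ccccc4)cc(OCc4ccccc4)c3C(=O)[C@@H]2[C@@H](C(=O)c2c(O)cc(OC)cc2OCc2ccccc2)[C@@H](O)c2ccc(OC)cc2)cc1 | intermediate
15 | (2S,3R,2''S,3''R)-5,7,5''-tris(benzyloxy)-7''-methoxy-2,2''-bis(4-methoxyphenyl)-[3,3''-bichromane]-4,4''-dione | COc1ccc([C@H]2Oc3cc(OCc4ccccc4)cc(OCc4ccccc4)c3C(=O)[C@@H]2[C@H]2C(=O)c3c(OCc4ccccc4)cc(OC)cc3O[C@@H]2c2ccc(OC)cc2)cc1 | intermediate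
16 | ruixianglangdusu B, (2S,3R,2''S,3''R)-5,7,5''-trihydroxy-7''-methoxy-2,2''-bis(4-methoxyphenyl)-[3,3''-bichromane]-4,4''-dione | COc1ccc([C@H]2Oc3cc(O)cc(O)c3C(=O)[C@@H]2[C@H]2C(=O)c3c(O)cc(OC)cc3O[C@@H]2c2ccc(OC)cc2)cc1 | target

## Step count and least certain steps

Total: 10 steps. Longest linear sequence: 7 steps (4 → 5 → 6 → 8 → 9 → 13 → 15 → 16; steps 3, 4, 5, 6, 8, 9 and 10).

Step 8 (key step, carries the label). Three processes are most likely to go wrong.
- Acid-induced C–O ionisation of the oxirane with a 1,2-shift (Meinwald-type rearrangement) may run ahead of the photochemical C–C cleavage, because the bis(4-methoxyphenyl)oxirane is extremely sensitive to Lewis and Brønsted acids.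
- Face selectivity may be poor if the ylide adds to enedione that is not bound to scandium.
- Light-induced E/Z isomerisation of the enedione would place the aroyl groups cis.

Fallback with known chemistry, setting out from 9 and 11: irradiation at 420 nm in MeCN with 9,10-dicyanoanthracene alone, without any Lewis acid, is the established sensitised cycloaddition. It should give both dipole-orientation isomers as racemates: the drawn isomer of 13 together with the mirror-image adduct ent-13 F1, and the (2S,3R,4R,5R) 2,5-bis-epimer of 13 F2 together with its mirror image, the (2R,3S,4S,5S) isomer F3. The diastereomers would be separated on silica and each racemate resolved by preparative chromatography on a polysaccharide chiral stationary phase. The two (3R,4R) fractions are combined and the route is rejoined at 13. This replaces asymmetric induction by separation of enantiomers.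

Step 9 (carries the label). The most likely failures are loss of the C3 or C3'' proton from the benzylic cation (E1) or acid-catalysed retro-oxa-Michael opening, either of which erases a stereocentre that step 8 has set. Capture of the cation by the carbonyl oxygen of the other aroyl group, and cleavage of benzyl ethers in the ionising medium, are further risks.

Fallback with known chemistry, setting out from 13: hydrogenolysis over Pd/C in AcOH/EtOAc, known to cleave the benzylic C–O bonds of 2,5-diaryloxolanes, should cut both ring C–O bonds and the three benzyl ethers. Both isomers carried as 13 would give the same open diketone (2S,3S)-1-(2,6-dihydroxy-4-methoxyphenyl)-2,3-bis[(4-methoxyphenyl)methyl]-4-(2,4,6-trihydroxyphenyl)butane-1,4-dione F4, with C3 and C3'' untouched. Dehydrogenative cyclisation of its two 2'-hydroxydihydrochalcone units with DDQ (2.2 equiv, dioxane), a known quinone oxidation that abstracts hydride from the 4-methoxybenzylic methylene and lets the ortho phenol capture the cation, would close both rings trans. The route is rejoined at 16, and step 10 falls away. This replaces the redox-neutral oxygen exchange by a reduction–oxidation relay.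

Step 6. The most likely failures are slow olefination, because the glyoxal rests as its cyclic hemiacetal, and conjugate cyclisation of an ortho phenol onto the newly formed enedione, triggered by the basicity of the ylide.

Fallback, setting out from 3 and 5: aldol addition of the dianion of 5 (LiN(SiMe3)2, 2.2 equiv, THF, −78 °C) to the aldehyde carbon of 3, used as its lithium phenoxide, should give the racemic hydroxy diketone 1-[2,4-bis(benzyloxy)-6-hydroxyphenyl]-4-[2-(benzyloxy)-6-hydroxy-4-methoxyphenyl]-2-hydroxybutane-1,4-dione F5. Acid-catalysed dehydration (TsOH, toluene, 60 °C) would rejoin the route at 9. Steps 4 and 5 then fall away, and the enedione is formed only under acid, where the chelated phenols are poor nucleophiles.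

Step 2. The most likely failures are over-oxidation to the arylglyoxylic acid and oxidative cyclisation onto the free ortho phenol, since the product sits as a hemiacetal that selenium dioxide can oxidise further.

Fallback, setting out from 2: side-chain bromination with CuBr2 (EtOAc/CHCl3, reflux), as in step 4, would give 1-[2,4-bis(benzyloxy)-6-hydroxyphenyl]-2-bromoethan-1-one F6. Kornblum oxidation in DMSO at 40–60 °C would then give the glyoxal, and the route is rejoined at 3. This replaces direct C–H oxidation by halogenation followed by oxygen transfer from the sulfoxide.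

## Further compounds

F1 | step 8 | ent-13, {(2S,3S,4S,5R)-4-[2,4-bis(benzyloxy)-6-hydroxybenzoyl]-2,5-bis(4-methoxyphenyl)oxolan-3-yl}[2-(benzyloxy)-6-hydroxy-4-methoxyphenyl]methanone | COc1ccc([C@@H]2O[C@H](c3ccc(OC)cc3)[C@@H](C(=O)c3c(O)cc(OC)cc3OCc3ccccc3)[C@@H]2C(=O)c2c(O)cc(OCc3ccccc3)cc2OCc2ccccc2)cc1
F2 | step 8 | (2S,3R,4R,5R) 2,5-bis-epimer of 13 (aryl groups 2,5-cis, aroyl groups 3,4-trans, unit 2 aroyl cis to its neighbouring aryl) | COc1ccc([C@@H]2O[C@H](c3ccc(OC)cc3)[C@H](C(=O)c3c(O)cc(OC)cc3OCc3ccccc3)[C@H]2C(=O)c2c(O)cc(OCc3ccccc3)cc2OCc2ccccc2)cc1
F3 | step 8 | (2R,3S,4S,5S) stereoisomer of the same oxolane, mirror image of the 2,5-bis-epimer of 13 | COc1ccc([C@H]2O[C@@H](c3ccc(OC)cc3)[C@@H](C(=O)c3c(O)cc(OC)cc3OCc3ccccc3)[C@@H]2C(=O)c2c(O)cc(OCc3ccccc3)cc2OCc2ccccc2)cc1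
F4 | step 9 | (2S,3S)-1-(2,6-dihydroxy-4-methoxyphenyl)-2,3-bis[(4-methoxyphenyl)methyl]-4-(2,4,6-trihydroxyphenyl)butane-1,4-dione | COc1ccc(C[C@H](C(=O)c2c(O)cc(O)cc2O)[C@H](Cc2ccc(OC)cc2)C(=O)c2c(O)cc(OC)cc2O)cc1
F5 | step 6 | 1-[2,4-bis(benzyloxy)-6-hydroxyphenyl]-4-[2-(benzyloxy)-6-hydroxy-4-methoxyphenyl]-2-hydroxybutane-1,4-dione (racemate) | O=C(CC(O)C(=O)c1c(O)cc(OCc2ccccc2)cc1OCc1ccccc1)c1c(O)cc(OC)cc1OCc1ccccc1
F6 | step 2 | 1-[2,4-bis(benzyloxy)-6-hydroxyphenyl]-2-bromoethan-1-one | O=C(CBr)c1c(O)cc(OCc2ccccc2)cc1OCc1ccccc1
A1 | alternative 1 | 4-methoxychroman cycloadduct: unit 1 as 5,7-bis(benzyloxy)-4-methoxy-2-(4-methoxyphenyl)chroman-3-yl, unit 2 as the finished (2S,3R)-5-hydroxy-7-methoxy-2-(4-methoxyphenyl)chroman-4-one | COc1ccc([C@H]2Oc3cc(OCc4ccccc4)cc(OCc4ccccc4)c3[C@@H](OC)[C@@H]2[C@H]2C(=O)c3c(O)cc(OC)cc3O[C@@H]2c2ccc(OC)cc2)cc1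
A2 | alternative 1 | (2S,3R)-5-hydroxy-7-methoxy-2-(4-methoxyphenyl)-3-[(E)-2-(4-methoxyphenyl)ethenyl]chroman-4-one | COc1ccc(/C=C/[C@H]2C(=O)c3c(O)cc(OC)cc3O[C@@H]2c2ccc(OC)cc2)cc1
A3 | alternative 1 | 3,5-bis(benzyloxy)-2-(dimethoxymethyl)phenol | COC(OC)c1c(O)cc(OCc2ccccc2)cc1OCc1ccccc1
A4 | alternative 2 | (2S,3R,2''S,3''R)-5,7-bis(benzyloxy)-5'',7''-dimethoxy-2,2''-bis(4-methoxyphenyl)-[3,3''-bichromane]-4,4''-dione | COc1ccc([C@H]2Oc3cc(OCc4ccccc4)cc(OCc4ccccc4)c3C(=O)[C@@H]2[C@H]2C(=O)c3c(OC)cc(OC)cc3O[C@@H]2c2ccc(OC)cc2)cc1
A5 | alternative 2 | (2E,3E)-1-[2,4-bis(benzyloxy)-6-hydroxyphenyl]-4-(2-hydroxy-4,6-dimethoxyphenyl)-2,3-bis(4-methoxybenzylidene)butane-1,4-dione | COc1ccc(/C=C(/C(=O)c2c(O)cc(OCc3ccccc3)cc2OCc2ccccc2)C(=C/c2ccc(OC)cc2)\C(=O)c2c(O)cc(OC)cc2OC)cc1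
A6 | alternative 3 | (2S,3R)-5,7-dimethoxy-2-(4-methoxyphenyl)-3-[2-oxo-2-(2,4,6-tribenzyloxyphenyl)ethyl]chroman-4-one | O=C(C[C@H]1C(=O)c2c(OC)cc(OC)cc2O[C@@H]1c1ccc(OC)cc1)c1c(OCc2ccccc2)cc(OCc2ccccc2)cc1OCc1ccccc1
A7 | alternative 3 | [2-(2-hydroxy-4,6-dimethoxybenzoyl)-3-(4-methoxyphenyl)cyclopropyl](2,4,6-tribenzyloxyphenyl)methanone, single enantiomer, aryl trans to the hydroxyaroyl group and the two aroyl groups trans | COc1ccc([C@H]2[C@H](C(=O)c3c(O)cc(OC)cc3OC)[C@H]2C(=O)c2c(OCc3ccccc3)cc(OCc3ccccc3)cc2OCc2ccccc2)cc1
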